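**Assumption and conventions.** The target SMILES is read as the (3R) enantiomer (CIP order at C3: OH > C4 > C2 > ring B). Flavonoid numbering is used (O1, C2, C3, C4, C4a–C8a; primed locants for ring B). Prenyl = 3-methylbut-2-en-1-yl, MOM = methoxymethyl, TIPS = triisopropylsilyl, TMS = trimethylsilyl, Ts = 4-methylphenylsulfonyl.

**Check of the key-step structures.** The E allylic alcohol has cis aryl groups, the oxirane is the cis-diaryl (2R,3R) isomer, and its ring B carbon has the same spatial arrangement as C3 of the target. The D-(−)-tartrate is the correct enantiomer: the L-(+) catalyst gives the 2S glycidol series, and the target needs the opposite face. No constitution or configuration had to be corrected. The design changes are: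
- O1 carries TIPS and not tert-butyldimethylsilyl.
- C4 is taken to the ketone before O1 is unmasked.
- Ring C is closed by phenoxide displacement of a primary tosylate.
- The MOM groups are removed without protic acid.

## Structural features

The target is a 3-hydroxyisoflavanone: ring A is fused to the dihydropyranone ring C (2,3-dihydro-4H-chromen-4-one), and ring B is attached at C3. Ring A is a fully substituted phloroglucinol unit with hydroxyls at C5 and C7 flanking a prenyl group at C6. Ring B carries 2′-OMe, 3′-prenyl and 4′-OH in a contiguous pattern. C3 is the only stereocentre (R); it is fully substituted (OH, ring B, the C2 methylene, the C4 carbonyl), so no neighbouring centre can relay stereochemistry and no epimerisable hydrogen exists. The fragile groups are the two prenyl alkenes (oxidants; acid-induced cyclisation onto the ortho phenols to 2,2-dimethylchromans), the tertiary benzylic α-ketol (acid ionisation leading to dehydration to the isoflavone or loss of configuration; base-induced ketol shift) and the electron-rich phenols. The real difficulties are the enantioselective construction of the oxygenated quaternary C3 beside two other alkenes, the ring A regiochemistry (6- versus 8-prenyl, that is O1 versus O5 in ring closure), and the crowded ring B. The key step exploits that C3 bears an oxygen, ring B and C2 and stands next to the oxygenated benzylic C4 on ring A. This is the pattern of an epoxidised (E)-2,3-diarylprop-2-en-1-ol, whose C2 hydroxyl can steer a reagent-controlled epoxidation past the prenyl alkenes.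

## Logic of the disconnections

24 ⇒ 22. Cut: the three aryl O–CH2OCH3 bonds. Reason: the phenols must stay masked until ring C is closed, so that only O1 can cyclise and the rings survive oxidation. Gain: none in skeleton; every skeletal bond is already present in 22. Demand: acetal cleavage without protic acid, because the prenyl groups and the tertiary benzylic C3–OH are acid-labile.

22 ⇒ 20 (through 21). Cut: O1–C2. Reason: an aryl alkyl ether on a primary carbon is the natural product of a phenoxide displacement, and O1 is the one ring A oxygen that carries a silyl group. Gain: ring C is opened to an acyclic chain. Demand: O1 is released only after C4 is a ketone. A free O1 phenol ortho to an sp3 C4 bearing an ester or hydroxyl on this ring would be an ortho-quinone methide precursor.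

20 ⇒ 19 ⇒ 18. Cut: none in the skeleton; C4=O comes from C4–OH and the sulfonate from the primary hydroxyl. Reason: the oxidant must see only one oxidisable alcohol, and the same sulfonate later serves as the leaving group. Gain: 18 is a plain triol. Demand: selective sulfonylation of a hindered primary hydroxyl, and an oxidant that does not cleave the C3–C4 diol.

18 ⇒ 17. Cut: C4–OH (from water). Reason: C4 is the benzylic carbon of the oxirane on the trioxygenated ring and opens there; the C3–O bond is never broken. Gain: the triol collapses to the epoxy alcohol. Demand: opening at C4 only, without 1,2-shift, under conditions that spare acetals and alkenes.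

17 ⇒ 16. Cut: C3–O and C4–O of the oxirane. Reason: a directed, reagent-controlled epoxidation sets C3 and ignores the prenyl alkenes. Gain: the only stereocentre of the target is removed, leaving an achiral E alkene. Demand: high facial selectivity on a 2,3-diaryl allylic alcohol and survival of an electron-rich epoxide.

16 ⇒ 15 ⇒ 14. Cut: none; the primary alcohol comes from the ester and acid. Reason: the acid is the direct product of the condensation that fixes the alkene geometry. Gain: access to a crystallisable E acid. Demand: 1,2-reduction without touching the alkene geometry or the aryl silyl ether.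

14 ⇒ 13 + 8. Cut: C3=C4. Reason: the condensation of an arylacetic acid with an aryl aldehyde gives the E acid with cis aryl groups, the geometry the epoxidation needs. Gain: the molecule splits into a ring B fragment and a ring A fragment of similar size. Demand: O1 must be blocked, otherwise a 3-arylcoumarin forms.

8 ⇒ 7 ⇒ 6. Cut: O1–Si and C4a–CHO. Reason: a phenol-directed ortho-formylation places the aldehyde next to the one free hydroxyl, which thereby becomes O1. Gain: 6 is symmetric, so only one formylation product is possible. Demand: formylation under non-acidic conditions.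

6 ⇒ 5 ⇒ 3 + 4. Cut: O–Si and C6–CH2 of the prenyl group. Reason: the position between two OMOM groups is the most easily metalated one. Gain: the prenyl group is placed para to the future O1 without isomers. Demand: a silyl ether that neither directs metalation nor is attacked by n-BuLi.

3 ⇒ 2 ⇒ 1. Cut: two O–CH2 bonds and one O–Si bond. Reason: one oxygen of the symmetric triol must be set apart from the other two. Gain: a cheap symmetric starting material. Demand: acceptance of a statistical monosilylation, controlled by an excess of 1.

13 ⇒ 12 ⇒ 11. Cut: C1′–CH2. Reason: the bromine of 11 sits exactly where the side chain is needed. Gain: the two-carbon arm becomes a standard cross-coupling. Demand: coupling of an electron-rich ortho-substituted aryl bromide without harming the prenyl alkene.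

11 ⇒ 10 + 4; 10 ⇒ 9. Cut: C3′–CH2 of the prenyl group and O–CH2 of the acetal. Reason: the proton between OMe and OMOM is the most acidic one of 10. Gain: 9 already has the 1′,2′,4′ pattern. Demand: a base that deprotonates without bromine–lithium exchange.

## Other disconnections considered

Alternative 1: The cut runs through ring B itself (C2′–C3′ and C4′–C5′, with C1′–C2′ broken and re-formed).
- Forward key step: heating cyclobutenone A2, which already carries the C3 centre, with the prenyl siloxyalkyne A3 would give a vinylketene, then a [2+2] adduct, and after ring opening and 6π closure the phenol A1.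
- In its favour: the alkyne dictates the contiguous 2′-O/3′-prenyl/4′-O pattern. This is better than the chosen plan, where that pattern depends on amide-base metalation of a bromoarene (step 8). The 2′-hydroxyl also emerges free for methylation, and the cascade is thermal and neutral.
- Against it here: the step creates no stereocentre, so C3 has to be made earlier and carried through a strained enone. The ketene intermediates must pass two prenyl alkenes at about 80–110 °C. Ring C still has to be closed afterwards by bromine–lithium exchange onto a hindered ester.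
- Comparison: on ring A structure the two plans are equal (bromine marks C4a there, a silyl group marks O1 here). On ring B, and on mildness toward acid-sensitive groups, the alternative is the better. On stereocontrol the chosen plan is better, since step 14 creates C3. On step economy the alternative is expected to be clearly longer, because A2 and A3 are multi-step fragments.

Alternative 2: The cut is the aryl ether bond O1–C8a.
- Forward key step: carbonate base would convert the primary hydroxyl of fluoro ketone A5 into an alkoxide that displaces fluoride through a Meisenheimer adduct to give A4.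
- In its favour: the site of ring closure is fixed by the fluorine atom, so the three ring A oxygens need no differentiation. This is better than the chosen plan, which spends a statistical silylation and a silyl off/on pair on that problem. The C4 ketone is present before closure, which is equal to the chosen plan after its reordering.
- Against it here: the fluorinated ring carries two alkoxy donors, and its ketone is twisted by two ortho substituents, so activation is weak. The β-hydroxy ketone alkoxide can lose formaldehyde by retro-aldol cleavage. The tertiary C3 oxygen must be carried as an acetal that is hard to install and needs acid at the ionisable C3 for removal. The C3 centre must come from a separate asymmetric step that again has to discriminate the prenyl alkenes.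
- Comparison: mechanistically the closure is as simple as the tosylate displacement used here (equal). Ring A economy is better. The source of stereocontrol and the end-game deprotection are weaker. Overall step count is expected to be similar.

Alternative 3: The cut is C3–C4.
- Forward key step: a chiral triazolium-derived carbene would add to the aldehyde of A7, and the resulting Breslow intermediate would attack the tethered ring B ketone to give A6. A6 is identical in constitution with 22. A7 would be assembled from 7 and bromo ketone A8.
- In its favour: one catalytic, redox-neutral step forms ring C, the C3–C4 bond, the ketone and the stereocentre, with no epoxide and no redox adjustment. On step economy this is better than the chosen plan by several steps. It also shares the ring A chemistry up to 7 (equal).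
- Against it here: the aldehyde is di-ortho-substituted and electron-rich, so carbene addition is slow. The ketone bears an ortho methoxy group. The benzoin step is reversible, which can erode enantiomeric purity. Base can enolise the aryloxymethyl ketone.
- Comparison: structurally it reaches the same late intermediate more directly (better). Mechanistically its selectivity rests on a catalyst–substrate fit that is not secured for this substitution pattern. The chosen plan relies on a facial rule that does not depend on the aryl substituents, which is better for predictability.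

Key step: step 14

## Route

Step 1
Reactants: 1 phloroglucinol
Product: 2 5-(triisopropylsilyloxy)benzene-1,3-diol
Conditions: TIPSCl (0.33 equiv), imidazole, DMF, 0 °C → rt
Reagents that add atoms: chlorotriisopropylsilane, CC(C)[Si](Cl)(C(C)C)C(C)C
Why: Statistical O-silylation; with 1 in threefold excess the monosilyl ether should dominate and unreacted 1 is removed with water; the bulky silyl ether marks the oxygen that becomes O1 and does not direct metalation.

Step 2
Reactants: 2 5-(triisopropylsilyloxy)benzene-1,3-diol
Product: 3 1,3-bis(methoxymethoxy)-5-(triisopropylsilyloxy)benzene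
Conditions: MOMCl, i-Pr2NEt, CH2Cl2, 0 °C → rt
Reagents that add atoms: chloromethyl methyl ether, COCCl
Why: Williamson-type acetalisation of both phenols under amine base, which leaves the aryl silyl ether intact; the two OMOM groups are the directing groups for the next step.

Step 3
Reactants: 3 1,3-bis(methoxymethoxy)-5-(triisopropylsilyloxy)benzene; 4 prenyl bromide
Product: 5 1,3-bis(methoxymethoxy)-2-prenyl-5-(triisopropylsilyloxy)benzene
Conditions: n-BuLi, THF, 0 °C; CuBr·SMe2 (10 mol%), 4, −78 °C → rt
Reagents that add atoms: none
Why: Directed ortho-metalation removes the proton flanked by two chelating OMOM groups, and copper-catalysed SN2 allylation with 4 places the prenyl group para to the silyloxy group (the future C6); the TIPS ether is inert to n-BuLi.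

Step 4
Reactants: 5 1,3-bis(methoxymethoxy)-2-prenyl-5-(triisopropylsilyloxy)benzene
Product: 6 3,5-bis(methoxymethoxy)-4-prenylphenol
Conditions: Bu4NF, THF, 0 °C
Reagents that add atoms: none
Why: Fluoride-induced Si–O cleavage frees the single phenol that will direct formylation; acetals and alkene are untouched.

Step 5
Reactants: 6 3,5-bis(methoxymethoxy)-4-prenylphenol
Product: 7 6-hydroxy-2,4-bis(methoxymethoxy)-3-prenylbenzaldehyde
Conditions: MgCl2, Et3N, (CH2O)n, MeCN, reflux
Reagents that add atoms: paraformaldehyde (as formaldehyde), C=O
Why: Casnati–Skattebøl ortho-formylation: the magnesium phenoxide delivers formaldehyde to the ortho carbon and an Oppenauer-type hydride transfer to a second formaldehyde gives the aldehyde; the two ortho positions of 6 are equivalent, so one isomer forms and the free hydroxyl is now defined as O1.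

Step 6
Reactants: 7 6-hydroxy-2,4-bis(methoxymethoxy)-3-prenylbenzaldehyde
Product: 8 2,4-bis(methoxymethoxy)-3-prenyl-6-(triisopropylsilyloxy)benzaldehyde
Conditions: TIPSCl, imidazole, DMF, rt
Reagents that add atoms: chlorotriisopropylsilane, CC(C)[Si](Cl)(C(C)C)C(C)C
Why: Silylation of the chelated phenol; chloride/imidazole is used because silyl triflates attack aryl MOM ethers; TIPS resists acetate and hydride in the following steps and blocks coumarin formation.

Step 7
Reactants: 9 4-bromo-3-methoxyphenol
Product: 10 1-bromo-2-methoxy-4-(methoxymethoxy)benzene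
Conditions: MOMCl, i-Pr2NEt, CH2Cl2, 0 °C → rt
Reagents that add atoms: chloromethyl methyl ether, COCCl
Why: Acetalisation of the phenol gives a second directing group ortho to the position that must carry the prenyl group.

Step 8
Reactants: 10 1-bromo-2-methoxy-4-(methoxymethoxy)benzene; 4 prenyl bromide
Product: 11 1-bromo-2-methoxy-4-(methoxymethoxy)-3-prenylbenzene
Conditions: lithium 2,2,6,6-tetramethylpiperidide (from the amine and n-BuLi), THF, −78 °C; CuBr·SMe2 (10 mol%), 4, −78 → 0 °C
Reagents that add atoms: none
Why: Amide-base directed ortho-metalation: the hindered lithium amide does not exchange bromine and removes the most acidic proton, the one between OMe and OMOM; the resulting aryllithium is not ortho to bromine (no aryne path) and is allylated under copper catalysis.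

Step 9
Reactants: 11 1-bromo-2-methoxy-4-(methoxymethoxy)-3-prenylbenzene
Product: 12 ethyl 2-[2-methoxy-4-(methoxymethoxy)-3-prenylphenyl]acetate
Conditions: BrZnCH2CO2Et, Pd2(dba)3 (2 mol%), XPhos (8 mol%), THF, 60 °C
Reagents that add atoms: ethyl (bromozincio)acetate (Reformatsky reagent), CCOC(=O)C[Zn]Br
Why: Negishi-type arylation of a zinc ester enolate (oxidative addition, transmetalation, reductive elimination); the bulky electron-rich phosphine handles the ortho-methoxy bromide, and acetal and alkene are tolerated.

Step 10
Reactants: 12 ethyl 2-[2-methoxy-4-(methoxymethoxy)-3-prenylphenyl]acetate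
Product: 13 2-[2-methoxy-4-(methoxymethoxy)-3-prenylphenyl]acetic acid
Conditions: LiOH, THF–MeOH–H2O, rt; then aq. HCl to pH 4, 0 °C
Reagents that add atoms: lithium hydroxide, [Li+].[OH-]
Why: Ester saponification; brief acidification to pH 4 in the cold leaves the aryl MOM ether intact.

Step 11
Reactants: 13 2-[2-methoxy-4-(methoxymethoxy)-3-prenylphenyl]acetic acid; 8 2,4-bis(methoxymethoxy)-3-prenyl-6-(triisopropylsilyloxy)benzaldehyde
Product: 14 (E)-3-[2,4-bis(methoxymethoxy)-3-prenyl-6-(triisopropylsilyloxy)phenyl]-2-[2-methoxy-4-(methoxymethoxy)-3-prenylphenyl]prop-2-enoic acid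
Conditions: Ac2O, Et3N, 110 °C; then H2O, THF, rt
Reagents that add atoms: none
Why: Perkin condensation (Oglialoro variant): the enolate of the mixed anhydride adds to the aldehyde and elimination of acetate gives the α-arylcinnamic acid as the E isomer with cis aryl groups, as in the phenylacetic acid/benzaldehyde case; the silyl ether prevents lactonisation and the amine buffers the acetals.

Step 12
Reactants: 14 (E)-3-[2,4-bis(methoxymethoxy)-3-prenyl-6-(triisopropylsilyloxy)phenyl]-2-[2-methoxy-4-(methoxymethoxy)-3-prenylphenyl]prop-2-enoic acid
Product: 15 methyl (E)-3-[2,4-bis(methoxymethoxy)-3-prenyl-6-(triisopropylsilyloxy)phenyl]-2-[2-methoxy-4-(methoxymethoxy)-3-prenylphenyl]prop-2-enoate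
Conditions: MeI, K2CO3, acetone, rt
Reagents that add atoms: iodomethane, CI
Why: SN2 O-alkylation of the carboxylate; mild carbonate in acetone leaves the aryl silyl ether and the alkene geometry unchanged.

Step 13
Reactants: 15 methyl (E)-3-[2,4-bis(methoxymethoxy)-3-prenyl-6-(triisopropylsilyloxy)phenyl]-2-[2-methoxy-4-(methoxymethoxy)-3-prenylphenyl]prop-2-enoate
Product: 16 (E)-3-[2,4-bis(methoxymethoxy)-3-prenyl-6-(triisopropylsilyloxy)phenyl]-2-[2-methoxy-4-(methoxymethoxy)-3-prenylphenyl]prop-2-en-1-ol
Conditions: i-Bu2AlH, CH2Cl2, −78 °C
Reagents that add atoms: none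
Why: 1,2-reduction of the hindered unsaturated ester by the aluminium hydride at low temperature, without conjugate reduction or isomerisation; acetals, silyl ether and prenyl groups are inert.

Step 14
Reactants: 16 (E)-3-[2,4-bis(methoxymethoxy)-3-prenyl-6-(triisopropylsilyloxy)phenyl]-2-[2-methoxy-4-(methoxymethoxy)-3-prenylphenyl]prop-2-en-1-ol
Product: 17 [(2R,3R)-3-[2,4-bis(methoxymethoxy)-3-prenyl-6-(triisopropylsilyloxy)phenyl]-2-[2-methoxy-4-(methoxymethoxy)-3-prenylphenyl]oxiran-2-yl]methanol
Conditions: t-BuOOH (decane), Ti(OiPr)4 (10 mol%), D-(−)-diisopropyl tartrate (13 mol%), 4 Å sieves, CH2Cl2, −25 °C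
Reagents that add atoms: tert-butyl hydroperoxide, CC(C)(C)OO
Why: Sharpless asymmetric epoxidation: 16 and the hydroperoxide exchange onto the dimeric titanium tartrate complex as alkoxide and peroxide, and the distal peroxide oxygen is passed to the alkene of the bound allylic alkoxide. The closest known case is (E)-2,3-diphenylprop-2-en-1-ol, a favourable class with a 2-substituent, a trans 3-substituent and no group cis to the hydroxymethyl carbon. The oxirane is closed by concerted suprafacial oxygen-atom transfer, both C–O bonds forming in one step. C3 is set by the reagent: the L-(+)-tartrate catalyst gives the 2S glycidol series, so the D-(−)-tartrate attacks the opposite face and gives 2R at the oxirane carbon bearing ring B, which is C3 (R) of 24. The second centre (C4, R) follows from the E geometry of 16 by stereospecific syn addition and is erased in step 17. Chemoselectivity over the two prenyl alkenes rests on the directing hydroxyl, since isolated trisubstituted alkenes are not epoxidised by titanium alkoxide and hydroperoxide at −25 °C. Survival of the electron-rich oxirane is supported by catalytic titanium, sieves, low temperature, the weakly donating silyl ether and the two ortho substituents that twist ring A out of conjugation with the C4–O bond; 17 should be passed on after filtration through base-washed silica.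

Step 15
Reactants: 17 [(2R,3R)-3-[2,4-bis(methoxymethoxy)-3-prenyl-6-(triisopropylsilyloxy)phenyl]-2-[2-methoxy-4-(methoxymethoxy)-3-prenylphenyl]oxiran-2-yl]methanol
Product: 18 (2R)-3-[2,4-bis(methoxymethoxy)-3-prenyl-6-(triisopropylsilyloxy)phenyl]-2-[2-methoxy-4-(methoxymethoxy)-3-prenylphenyl]propane-1,2,3-triol (both C3 epimers)
Conditions: HClO4 (2 mol%), THF–H2O (4:1), 0 °C; NaHCO3 quench
Reagents that add atoms: water, O
Why: Acid-catalysed hydrolytic epoxide opening at the benzylic carbon attached to the trioxygenated ring A (C4), where positive charge is best stabilised; the C3–O bond is not broken, so C3 keeps its configuration, and the C4 epimer mixture is irrelevant because C4 becomes a ketone.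

Step 16
Reactants: 18 (2R)-3-[2,4-bis(methoxymethoxy)-3-prenyl-6-(triisopropylsilyloxy)phenyl]-2-[2-methoxy-4-(methoxymethoxy)-3-prenylphenyl]propane-1,2,3-triol
Product: 19 (2R)-2,3-dihydroxy-3-[2,4-bis(methoxymethoxy)-3-prenyl-6-(triisopropylsilyloxy)phenyl]-2-[2-methoxy-4-(methoxymethoxy)-3-prenylphenyl]propyl 4-methylbenzenesulfonate (both C3 epimers)
Conditions: TsCl, Et3N, Bu2SnO (5 mol%), CH2Cl2, rt
Reagents that add atoms: 4-methylbenzenesulfonyl chloride, Cc1ccc(cc1)S(Cl)(=O)=O
Why: Tin-catalysed selective sulfonylation of the primary hydroxyl of a 1,2-diol through a stannylene acetal; the tertiary and the very hindered secondary benzylic hydroxyl should not react, and the sulfonate masks the only other oxidisable alcohol.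

Step 17
Reactants: 19 (2R)-2,3-dihydroxy-3-[2,4-bis(methoxymethoxy)-3-prenyl-6-(triisopropylsilyloxy)phenyl]-2-[2-methoxy-4-(methoxymethoxy)-3-prenylphenyl]propyl 4-methylbenzenesulfonate
Product: 20 (2R)-2-hydroxy-3-[2,4-bis(methoxymethoxy)-3-prenyl-6-(triisopropylsilyloxy)phenyl]-2-[2-methoxy-4-(methoxymethoxy)-3-prenylphenyl]-3-oxopropyl 4-methylbenzenesulfonate
Conditions: IBX, DMSO, rt
Reagents that add atoms: none
Why: IBX oxidation of the secondary benzylic alcohol to the aryl ketone; IBX converts 1,2-diols into α-ketols without C–C cleavage and leaves the tertiary alcohol, tosylate and alkenes alone; both epimers converge, and the ionisable benzylic C4–O bond is removed before O1 is freed.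

Step 18
Reactants: 20 (2R)-2-hydroxy-3-[2,4-bis(methoxymethoxy)-3-prenyl-6-(triisopropylsilyloxy)phenyl]-2-[2-methoxy-4-(methoxymethoxy)-3-prenylphenyl]-3-oxopropyl 4-methylbenzenesulfonate
Product: 22 (3R)-3-hydroxy-5,7-bis(methoxymethoxy)-3-[2-methoxy-4-(methoxymethoxy)-3-prenylphenyl]-6-prenyl-2,3-dihydro-4H-chromen-4-one, via tetrabutylammonium phenoxide 21 (not isolated)
Conditions: Bu4NF, THF, 0 °C → rt
Reagents that add atoms: none
Why: Fluoride cleaves the aryl O–Si bond and the phenoxide ortho to the ketone displaces the primary tosylate (intramolecular Williamson etherification, 6-exo-tet, possibly by way of the terminal oxirane that the phenoxide opens at its methylene carbon); neither path touches the C3–O bond, and because O5 and O7 remain acetals only O1 can close, which fixes the 6-prenyl regiochemistry.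

Step 19
Reactants: 22 (3R)-3-hydroxy-5,7-bis(methoxymethoxy)-3-[2-methoxy-4-(methoxymethoxy)-3-prenylphenyl]-6-prenyl-2,3-dihydro-4H-chromen-4-one
Product: 24 (3R)-3,5,7-trihydroxy-3-(4-hydroxy-2-methoxy-3-prenylphenyl)-6-prenyl-2,3-dihydro-4H-chromen-4-one, via tetrakis(trimethylsilyl) ether 23 (not isolated)
Conditions: TMSOTf, 2,2′-bipyridyl, MeCN, 0 °C → rt; then H2O, citric acid, rt
Reagents that add atoms: none
Why: Silyl triflate/2,2′-bipyridyl cleavage of aromatic MOM ethers: silyl transfer to the aryl oxygen with capture of the methoxymethyl cation by the pyridine base, then mild hydrolysis of the aryl and tertiary silyl ethers; the absence of free protic acid protects the prenyl groups from chroman formation and the tertiary benzylic C3–OH from ionisation and dehydration.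

## Compound list

1 | phloroglucinol (benzene-1,3,5-triol) | Oc1cc(O)cc(O)c1 | starting material
2 | 5-(triisopropylsilyloxy)benzene-1,3-diol | Oc1cc(O)cc(O[Si](C(C)C)(C(C)C)C(C)C)c1 | intermediate
3 | 1,3-bis(methoxymethoxy)-5-(triisopropylsilyloxy)benzene | COCOc1cc(OCOC)cc(O[Si](C(C)C)(C(C)C)C(C)C)c1 | intermediate
4 | prenyl bromide (1-bromo-3-methylbut-2-ene) | CC(C)=CCBr | starting material
5 | 1,3-bis(methoxymethoxy)-2-prenyl-5-(triisopropylsilyloxy)benzene | COCOc1cc(O[Si](C(C)C)(C(C)C)C(C)C)cc(OCOC)c1CC=C(C)C | intermediate
6 | 3,5-bis(methoxymethoxy)-4-prenylphenol | COCOc1cc(O)cc(OCOC)c1CC=C(C)C | intermediate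
7 | 6-hydroxy-2,4-bis(methoxymethoxy)-3-prenylbenzaldehyde | O=Cc1c(O)cc(OCOC)c(CC=C(C)C)c1OCOC | intermediate
8 | 2,4-bis(methoxymethoxy)-3-prenyl-6-(triisopropylsilyloxy)benzaldehyde | O=Cc1c(O[Si](C(C)C)(C(C)C)C(C)C)cc(OCOC)c(CC=C(C)C)c1OCOC | intermediate
9 | 4-bromo-3-methoxyphenol | COc1cc(O)ccc1Br | starting material
10 | 1-bromo-2-methoxy-4-(methoxymethoxy)benzene | COCOc1ccc(Br)c(OC)c1 | intermediate
11 | 1-bromo-2-methoxy-4-(methoxymethoxy)-3-prenylbenzene | COCOc1ccc(Br)c(OC)c1CC=C(C)C | intermediate
12 | ethyl 2-[2-methoxy-4-(methoxymethoxy)-3-prenylphenyl]acetate | CCOC(=O)Cc1ccc(OCOC)c(CC=C(C)C)c1OC | intermediate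
13 | 2-[2-methoxy-4-(methoxymethoxy)-3-prenylphenyl]acetic acid | OC(=O)Cc1ccc(OCOC)c(CC=C(C)C)c1OC | intermediate
14 | (E)-3-[2,4-bis(methoxymethoxy)-3-prenyl-6-(triisopropylsilyloxy)phenyl]-2-[2-methoxy-4-(methoxymethoxy)-3-prenylphenyl]prop-2-enoic acid | OC(=O)/C(=C/c1c(O[Si](C(C)C)(C(C)C)C(C)C)cc(OCOC)c(CC=C(C)C)c1OCOC)c1ccc(OCOC)c(CC=C(C)C)c1OC | intermediate
15 | methyl (E)-3-[2,4-bis(methoxymethoxy)-3-prenyl-6-(triisopropylsilyloxy)phenyl]-2-[2-methoxy-4-(methoxymethoxy)-3-prenylphenyl]prop-2-enoate | COC(=O)/C(=C/c1c(O[Si](C(C)C)(C(C)C)C(C)C)cc(OCOC)c(CC=C(C)C)c1OCOC)c1ccc(OCOC)c(CC=C(C)C)c1OC | intermediate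
16 | (E)-3-[2,4-bis(methoxymethoxy)-3-prenyl-6-(triisopropylsilyloxy)phenyl]-2-[2-methoxy-4-(methoxymethoxy)-3-prenylphenyl]prop-2-en-1-ol | OC/C(=C/c1c(O[Si](C(C)C)(C(C)C)C(C)C)cc(OCOC)c(CC=C(C)C)c1OCOC)c1ccc(OCOC)c(CC=C(C)C)c1OC | intermediate
17 | [(2R,3R)-3-[2,4-bis(methoxymethoxy)-3-prenyl-6-(triisopropylsilyloxy)phenyl]-2-[2-methoxy-4-(methoxymethoxy)-3-prenylphenyl]oxiran-2-yl]methanol | COc1c([C@@]2(O[C@@H]2c3c(O[Si](C(C)C)(C(C)C)C(C)C)cc(OCOC)c(CC=C(C)C)c3OCOC)CO)ccc(OCOC)c1CC=C(C)C | intermediate
18 | (2R)-3-[2,4-bis(methoxymethoxy)-3-prenyl-6-(triisopropylsilyloxy)phenyl]-2-[2-methoxy-4-(methoxymethoxy)-3-prenylphenyl]propane-1,2,3-triol, both C3 epimers | COc1c([C@@](C(O)c2c(O[Si](C(C)C)(C(C)C)C(C)C)cc(OCOC)c(CC=C(C)C)c2OCOC)(O)CO)ccc(OCOC)c1CC=C(C)C | intermediate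
19 | (2R)-2,3-dihydroxy-3-[2,4-bis(methoxymethoxy)-3-prenyl-6-(triisopropylsilyloxy)phenyl]-2-[2-methoxy-4-(methoxymethoxy)-3-prenylphenyl]propyl 4-methylbenzenesulfonate, both C3 epimers | COc1c([C@@](C(O)c2c(O[Si](C(C)C)(C(C)C)C(C)C)cc(OCOC)c(CC=C(C)C)c2OCOC)(O)COS(=O)(=O)c2ccc(C)cc2)ccc(OCOC)c1CC=C(C)C | intermediate
20 | (2R)-2-hydroxy-3-[2,4-bis(methoxymethoxy)-3-prenyl-6-(triisopropylsilyloxy)phenyl]-2-[2-methoxy-4-(methoxymethoxy)-3-prenylphenyl]-3-oxopropyl 4-methylbenzenesulfonate | COc1c([C@@](C(=O)c2c(O[Si](C(C)C)(C(C)C)C(C)C)cc(OCOC)c(CC=C(C)C)c2OCOC)(O)COS(=O)(=O)c2ccc(C)cc2)ccc(OCOC)c1CC=C(C)C | intermediate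
21 | tetrabutylammonium phenoxide of desilylated 20: (2R)-2-hydroxy-3-[6-oxido-2,4-bis(methoxymethoxy)-3-prenylphenyl]-2-[2-methoxy-4-(methoxymethoxy)-3-prenylphenyl]-3-oxopropyl 4-methylbenzenesulfonate | COc1c([C@@](C(=O)c2c([O-])cc(OCOC)c(CC=C(C)C)c2OCOC)(O)COS(=O)(=O)c2ccc(C)cc2)ccc(OCOC)c1CC=C(C)C.CCCC[N+](CCCC)(CCCC)CCCC | intermediate
22 | (3R)-3-hydroxy-5,7-bis(methoxymethoxy)-3-[2-methoxy-4-(methoxymethoxy)-3-prenylphenyl]-6-prenyl-2,3-dihydro-4H-chromen-4-one | COc1c([C@@]2(O)COc3cc(OCOC)c(CC=C(C)C)c(OCOC)c3C2=O)ccc(OCOC)c1CC=C(C)C | intermediate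
23 | (3R)-3-[2-methoxy-3-prenyl-4-(trimethylsilyloxy)phenyl]-6-prenyl-3,5,7-tris(trimethylsilyloxy)-2,3-dihydro-4H-chromen-4-one | COc1c([C@@]2(O[Si](C)(C)C)COc3cc(O[Si](C)(C)C)c(CC=C(C)C)c(O[Si](C)(C)C)c3C2=O)ccc(O[Si](C)(C)C)c1CC=C(C)C | intermediate
24 | (3R)-3,5,7-trihydroxy-3-(4-hydroxy-2-methoxy-3-prenylphenyl)-6-prenyl-2,3-dihydro-4H-chromen-4-one | COc1c([C@@]2(O)COc3cc(O)c(CC=C(C)C)c(O)c3C2=O)ccc(O)c1CC=C(C)C | target

## Step count and risk

Total: 19 steps. Longest linear sequence: 15 steps (steps 1–6 and 11–19, from 1); the ring B branch (steps 7–10) joins at step 11.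

**Step 14 (key step).** Most likely failure: titanium-promoted ionisation of the C4–O bond of 17, with a 1,2-shift or capture by isopropanol or tert-butanol, because C4 is benzylic to a trioxygenated ring. A second failure is slow turnover, caused by the di-ortho-substituted ring A and competing binding of the acetal oxygens, which would lower the enantioselectivity. Fallback: a different catalyst class for the same bond formation, setting out from 16 and returning at 17. This is the vanadium-catalysed asymmetric epoxidation of allylic alcohols with VO(OiPr)3 (1–2 mol%), a C2-symmetric bishydroxamic acid ligand (the enantiomer that gives the 2R series) and t-BuOOH in toluene at 0 °C. The medium is far less Lewis acidic toward the product, and the reaction is known for 2,3-disubstituted and trisubstituted allylic alcohols. No new compound arises.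

**Step 8.** Most likely failure: incomplete metalation (the ring proton and the amine are close in acidity), metalation next to bromine followed by aryne formation or bromine migration, or allylic transposition in the alkylation. Fallback: reverse the order so that n-BuLi can be used on a halogen-free ring, setting out from 10 and returning at 13. Bromine–lithium exchange of 10 (n-BuLi, −78 °C) and addition to ethylene oxide should give 2-[2-methoxy-4-(methoxymethoxy)phenyl]ethan-1-ol F1. Treatment of its lithium alkoxide with n-BuLi, metalation between OMe and OMOM and copper-catalysed reaction with 4 should give 2-[2-methoxy-4-(methoxymethoxy)-3-prenylphenyl]ethan-1-ol F2. Oxidation with TEMPO/PhI(OAc)2 in aqueous MeCN would give 13. Steps 8–10 are replaced.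

**Step 11.** Most likely failure: slow addition of the anhydride enolate to the di-ortho-substituted, electron-rich aldehyde. Prolonged heating could then let acetate strip the ortho silyl group (lactonisation to a 3-arylcoumarin) or erode the E/Z ratio. Fallback: a low-temperature aldol route, setting out from 12 and 8 and returning at 16. The lithium enolate of 12 (LiN(iPr)2, THF, −78 °C) should add to 8 to give ethyl 3-hydroxy-3-[2,4-bis(methoxymethoxy)-3-prenyl-6-(triisopropylsilyloxy)phenyl]-2-[2-methoxy-4-(methoxymethoxy)-3-prenylphenyl]propanoate F3. Acetylation and DBU-induced elimination should give ethyl (E)-3-[2,4-bis(methoxymethoxy)-3-prenyl-6-(triisopropylsilyloxy)phenyl]-2-[2-methoxy-4-(methoxymethoxy)-3-prenylphenyl]prop-2-enoate F4. The E ester is separated from any Z ester, and i-Bu2AlH reduction gives 16. Steps 10–13 are replaced.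

**Step 15.** Most likely failure: the C4 cation undergoes a 1,2-shift (semipinacol rearrangement) faster than water traps it, or ionisation spreads to the tertiary benzylic C3–O bond and erodes the stereocentre. Fallback: chelation-controlled opening without a free cation, setting out from 17 and returning at 18. Ti(OiPr)4 (1.5 equiv) and benzoic acid in CH2Cl2 should deliver benzoate from the titanium alkoxide chelate to C4 and give (2R)-2,3-dihydroxy-1-[2,4-bis(methoxymethoxy)-3-prenyl-6-(triisopropylsilyloxy)phenyl]-2-[2-methoxy-4-(methoxymethoxy)-3-prenylphenyl]propyl benzoate F5. Reductive removal of the benzoate with i-Bu2AlH at −78 °C would give 18.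

**Step 19.** Most likely failure: incomplete acetal cleavage at the MOM groups flanked by the C6 prenyl group, or silyl-triflate-induced ionisation of the tertiary benzylic C3–O bond with dehydration to the isoflavone. Fallback: a change of mechanism from silyl transfer to proton-catalysed acetal exchange with methanol, setting out from 22 and returning at 24. Dilute HCl in MeOH is used at 0 °C → rt and stopped as soon as the last acetal is gone. This is the classical end of prenylated flavonoid syntheses. No new compound arises.

## Further compounds

F1 | step 8 | 2-[2-methoxy-4-(methoxymethoxy)phenyl]ethan-1-ol | OCCc1ccc(OCOC)cc1OC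
F2 | step 8 | 2-[2-methoxy-4-(methoxymethoxy)-3-prenylphenyl]ethan-1-ol | OCCc1ccc(OCOC)c(CC=C(C)C)c1OC
F3 | step 11 | ethyl 3-hydroxy-3-[2,4-bis(methoxymethoxy)-3-prenyl-6-(triisopropylsilyloxy)phenyl]-2-[2-methoxy-4-(methoxymethoxy)-3-prenylphenyl]propanoate (diastereomer mixture) | CCOC(=O)C(c1ccc(OCOC)c(CC=C(C)C)c1OC)C(O)c1c(O[Si](C(C)C)(C(C)C)C(C)C)cc(OCOC)c(CC=C(C)C)c1OCOC
F4 | step 11 | ethyl (E)-3-[2,4-bis(methoxymethoxy)-3-prenyl-6-(triisopropylsilyloxy)phenyl]-2-[2-methoxy-4-(methoxymethoxy)-3-prenylphenyl]prop-2-enoate | CCOC(=O)/C(=C/c1c(O[Si](C(C)C)(C(C)C)C(C)C)cc(OCOC)c(CC=C(C)C)c1OCOC)c1ccc(OCOC)c(CC=C(C)C)c1OC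
F5 | step 15 | (2R)-2,3-dihydroxy-1-[2,4-bis(methoxymethoxy)-3-prenyl-6-(triisopropylsilyloxy)phenyl]-2-[2-methoxy-4-(methoxymethoxy)-3-prenylphenyl]propyl benzoate (configuration at C1 immaterial) | COc1c([C@@](C(OC(=O)c2ccccc2)c2c(O[Si](C(C)C)(C(C)C)C(C)C)cc(OCOC)c(CC=C(C)C)c2OCOC)(O)CO)ccc(OCOC)c1CC=C(C)C
F0 | step 14 | none | none
F0 | step 19 | none | none
A1 | alternative 1 | methyl (2R)-3-[2-bromo-3,5-bis(methoxymethoxy)-4-prenylphenoxy]-2-(2-hydroxy-3-prenyl-4-triisopropylsilyloxyphenyl)-2-(triethylsilyloxy)propanoate | Oc1c([C@@](C(=O)OC)(O[Si](CC)(CC)CC)COc2cc(OCOC)c(CC=C(C)C)c(OCOC)c2Br)ccc(O[Si](C(C)C)(C(C)C)C(C)C)c1CC=C(C)C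
A2 | alternative 1 | methyl (2R)-3-[2-bromo-3,5-bis(methoxymethoxy)-4-prenylphenoxy]-2-(4-oxocyclobut-2-en-1-yl)-2-(triethylsilyloxy)propanoate (ring carbon unspecified) | O=C1C=CC1[C@@](C(=O)OC)(O[Si](CC)(CC)CC)COc1cc(OCOC)c(CC=C(C)C)c(OCOC)c1Br
A3 | alternative 1 | triisopropyl[(5-methylhex-4-en-1-yn-1-yl)oxy]silane | CC(C)=CCC#CO[Si](C(C)C)(C(C)C)C(C)C
A4 | alternative 2 | (3R)-3,5,7-tris(methoxymethoxy)-3-[2-methoxy-4-(methoxymethoxy)-3-prenylphenyl]-6-prenyl-2,3-dihydro-4H-chromen-4-one | COc1c([C@@]2(OCOC)COc3cc(OCOC)c(CC=C(C)C)c(OCOC)c3C2=O)ccc(OCOC)c1CC=C(C)C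
A5 | alternative 2 | (2R)-1-[6-fluoro-2,4-bis(methoxymethoxy)-3-prenylphenyl]-3-hydroxy-2-(methoxymethoxy)-2-[2-methoxy-4-(methoxymethoxy)-3-prenylphenyl]propan-1-one | COc1c([C@@](C(=O)c2c(F)cc(OCOC)c(CC=C(C)C)c2OCOC)(OCOC)CO)ccc(OCOC)c1CC=C(C)C
A6 | alternative 3 | (3R)-3-hydroxy-5,7-bis(methoxymethoxy)-3-[2-methoxy-4-(methoxymethoxy)-3-prenylphenyl]-6-prenyl-2,3-dihydro-4H-chromen-4-one | COc1c([C@@]2(O)COc3cc(OCOC)c(CC=C(C)C)c(OCOC)c3C2=O)ccc(OCOC)c1CC=C(C)C
A7 | alternative 3 | 6-{2-[2-methoxy-4-(methoxymethoxy)-3-prenylphenyl]-2-oxoethoxy}-2,4-bis(methoxymethoxy)-3-prenylbenzaldehyde | O=Cc1c(OCC(=O)c2ccc(OCOC)c(CC=C(C)C)c2OC)cc(OCOC)c(CC=C(C)C)c1OCOC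
A8 | alternative 3 | 2-bromo-1-[2-methoxy-4-(methoxymethoxy)-3-prenylphenyl]ethan-1-one | BrCC(=O)c1ccc(OCOC)c(CC=C(C)C)c1OC
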